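**Retrosynthetic overview**

1. Numbering is that of the acid core, 1,2,3,4,4a,7,8,8a-octahydronaphthalene-1-carboxylic acid (C1 CO2R, C2 CH3, C4a and C8a angular CH3, C5 side chain, C5=C6; ring A = C1–C4, C4a, C8a; ring B = C4a–C8a). Target 23 ⇒ acid 19 + (R)-solketal 20 (ester C–O bond; acetate last).
2. 19 ⇒ enedione ester 12: the C5 side chain comes from Negishi coupling of the C5 enol triflate, and the C4 carbonyl is removed by Wolff–Kishner reduction. Ring B of 12 ⇒ aldol condensation of a C4a acetyl group (C5, C6) with a C7 aldehyde.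
3. 12 ⇒ keto lactone 9, in which a temporary δ-lactone (C1 carboxyl tied to O–C7) masks the ester and the aldehyde; it is opened after the key step.
4. 9 ⇒ allyl vinyl ether 7 in one operation: Claisen rearrangement (C4a–C8a), then intramolecular Michael addition (C2–C3, closes ring A). 7 ⇒ (R)-carbinol 5 + 3-methylpentane-2,4-dione 6; 5 ⇒ acetyl lactone 4 ⇒ 1 + 2. Ring order: lactone (temporary), ring A, ring B.
5. Enabling feature: C1 carries the carboxyl between C8a and C2, so C8a=C1–C2(O) is a 2-carboxyallyl unit that passes an O-bound carbon from C2 to C8a and then accepts a nucleophile at C2. C4a lies between C4 (ring A) and C5 (ring B), so it is the central carbon of 3-methylpentane-2,4-dione, whose two acetyl groups become C4/C3 and C5/C6.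

Key step: step 5

**Route**

Step 1
Reactants: 1 4-hydroxybutan-2-one; 2 2,2,6-trimethyl-4H-1,3-dioxin-4-one
Product: 3 3-oxobutyl 3-oxobutanoate
Conditions: PhMe, 110 °C, acetone distilled off
Reagents that add atoms: none
Why: Thermal cycloreversion of 2 gives acetylketene, which the primary alcohol should trap (acetoacetylation).

Step 2
Reactants: 3 3-oxobutyl 3-oxobutanoate
Product: 4 3-acetyl-4-methyl-5,6-dihydro-2H-pyran-2-one
Conditions: TiCl4 (2 equiv), pyridine (4 equiv), THF, 0 °C → rt
Reagents that add atoms: none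
Why: Intramolecular Knoevenagel condensation of the acetoacetate onto the methyl ketone should close the six-membered lactone, and the ring fixes the geometry of the tetrasubstituted alkene (carboxyl cis to C8).

Step 3
Reactants: 4 3-acetyl-4-methyl-5,6-dihydro-2H-pyran-2-one
Product: 5 3-[(1R)-1-hydroxyethyl]-4-methyl-5,6-dihydro-2H-pyran-2-one
Conditions: (S)-2-methyl-CBS-oxazaborolidine (15 mol %), catecholborane (1.5 equiv), PhMe, −78 °C; then MeOH
Reagents that add atoms: none
Why: Corey–Bakshi–Shibata 1,2-reduction of the alkenyl methyl ketone, with the tetrasubstituted alkenyl group as the large substituent, is expected to give the (R)-carbinol with the (S)-catalyst.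

Step 4
Reactants: 5 3-[(1R)-1-hydroxyethyl]-4-methyl-5,6-dihydro-2H-pyran-2-one; 6 3-methylpentane-2,4-dione
Product: 7 4-methyl-3-[(1S)-1-[(3-methyl-4-oxopent-2-en-2-yl)oxy]ethyl]-5,6-dihydro-2H-pyran-2-one (enol ether E/Z not controlled; this geometry is erased in step 5)
Conditions: PPh3, DIAD, THF, 0 °C → rt
Reagents that add atoms: none
Why: Mitsunobu alkylation of the acidic enol of 6 at oxygen (its carbon terminus is fully substituted) should proceed with SN2 inversion to the (S)-configured allyl vinyl ether.

Step 5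
Reactants: 7 4-methyl-3-[(1S)-1-[(3-methyl-4-oxopent-2-en-2-yl)oxy]ethyl]-5,6-dihydro-2H-pyran-2-one
Product: 9 (4aR,5S,8R,8aS)-5-acetyl-4a,5,8-trimethyl-3,4,4a,5,8,8a-hexahydro-1H-isochromene-1,6(7H)-dione (keto lactone; lactone trans-fused, 4a- and 5-methyl cis, 8-methyl trans to 4a-methyl), via (Z)-ethylidene lactone 8 (not isolated)
Conditions: o-xylene, 170 °C, sealed tube, 12 h; then t-BuOK (0.2 equiv), t-BuOH, 0 → 25 °C, same flask
Reagents that add atoms: none
Why: On heating, the allyl vinyl ether should undergo a Claisen rearrangement ([3,3]-sigmatropic shift, as known for O-allyl enol ethers of 1,3-diketones) that forms C4a–C8a, returns the enol ether carbon to an acetyl group (so C4a carries two identical acetyl groups and is not yet stereogenic) and moves the double bond out of the ring to give the (Z)-ethylidene lactone 8. The carbinol stereocentre is relayed to C8a: allylic 1,3-strain with the ring methyl group keeps its C–H bond near the alkene plane, so oxygen and migrating carbon stay on one face whether a chair or a boat is used, and its methyl group ends anti to C8a. Catalytic t-BuOK then gives the enolate of one acetyl group, which adds to the ethylidene carbon and closes ring A in a chair-like 6-endo-trig Michael addition with the ester carbonyl outside the new ring, the same closure as the second step of the α,α′-annulation of ketones with 2-(bromomethyl)acrylates. Three further stereocentres follow from C8a in this event: the lactone ring holds C8 near the plane of the acceptor, so the angular methyl is axial and the C2 methyl (anti to C8a on the alkene) becomes equatorial and trans to it; the acetyl group that does not react sits axial at C4a, away from the enolate oxygen and gauche to only one neighbour, which places the two angular methyls cis; C1 is equilibrated by the base to the equatorial carboxyl of the trans-fused lactone. The step needs selection between the two diastereotopic acetyl groups and conjugate addition instead of acylation by the lactone carbonyl; the first rests on the chair just described, the second on catalytic base under equilibrating conditions, in which the Michael adduct is the only stable product.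

Step 6
Reactants: 9 keto lactone
Product: 10 methyl (1S,2R,5S,6R)-5-acetyl-6-(2-bromoethyl)-2,5,6-trimethyl-4-oxocyclohexane-1-carboxylate
Conditions: HBr (g), MeOH, 0 → 40 °C
Reagents that add atoms: hydrogen bromide (Br); methanol (CO)
Why: Acid-mediated opening of the lactone with bromide at the primary O–CH2 carbon and Fischer esterification (the classical lactone to ω-bromo ester conversion) should unmask C1 as its methyl ester without touching the stereocentres.

Step 7
Reactants: 10 bromo ester
Product: 11 methyl (1S,2R,5S,6R)-5-acetyl-2,5,6-trimethyl-4-oxo-6-(2-oxoethyl)cyclohexane-1-carboxylate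
Conditions: Me3NO (anhydrous, 3 equiv), DMSO, 25 → 50 °C
Reagents that add atoms: trimethylamine N-oxide (C[N+](C)(C)[O-])
Why: Kornblum-type oxidation, in which the N-oxide oxygen displaces the primary bromide and loss of trimethylamine gives the aldehyde under nearly neutral conditions that spare the base-sensitive 1,3-diketone.

Step 8
Reactants: 11 keto aldehyde
Product: 12 methyl (1S,2R,4aR,8aR)-2,4a,8a-trimethyl-4,5-dioxo-1,2,3,4,4a,5,8,8a-octahydronaphthalene-1-carboxylate
Conditions: p-TsOH·H2O (10 mol %), PhMe, 80 °C, 4 Å molecular sieves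
Reagents that add atoms: none
Why: Intramolecular aldol condensation (6-enolendo-exo-trig) of the remaining acetyl group with the aldehyde should close ring B as the cis-fused cyclohexenone; the only other six-membered aldol (from C3) cannot dehydrate because it would give a bridgehead alkene.

Step 9
Reactants: 12 enedione ester
Product: 14 methyl (1S,2R,4aS,8aR)-2,4a,8a-trimethyl-4-oxo-5-{[(trifluoromethyl)sulfonyl]oxy}-1,2,3,4,4a,7,8,8a-octahydronaphthalene-1-carboxylate, via lithium enolate 13 (not isolated)
Conditions: LiBH(s-Bu)3 (L-Selectride, 1.05 equiv), THF, −78 °C; then N-(5-chloropyridin-2-yl)triflimide, −78 → 0 °C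
Reagents that add atoms: N-(5-chloropyridin-2-yl)-1,1,1-trifluoro-N-(trifluoromethanesulfonyl)methanesulfonamide (FC(F)(F)S(=O)(=O)N(c1ccc(Cl)cn1)S(=O)(=O)C(F)(F)F)
Why: Conjugate hydride addition to the β-unsubstituted cyclohexenone gives the C5 enolate regiospecifically for O-triflation, while the C4 ketone is shielded by the quaternary C4a and the syn-axial C8a methyl.

Step 10
Reactants: 15 5-bromo-2-methylpent-2-ene
Product: 16 bromo(4-methylpent-3-en-1-yl)zinc
Conditions: Zn dust (activated with 1,2-dibromoethane and Me3SiCl), LiCl, THF, 40 °C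
Reagents that add atoms: zinc ([Zn])
Why: Direct insertion of LiCl-activated zinc into the primary alkyl bromide should give the alkylzinc reagent and leave the trisubstituted alkene untouched.

Step 11
Reactants: 14 enol triflate; 16 bromo(4-methylpent-3-en-1-yl)zinc
Product: 17 methyl (1S,2R,4aR,8aR)-2,4a,8a-trimethyl-5-(4-methylpent-3-en-1-yl)-4-oxo-1,2,3,4,4a,7,8,8a-octahydronaphthalene-1-carboxylate
Conditions: PdCl2(dppf) (5 mol %), THF, 50 °C
Reagents that add atoms: none
Why: Negishi sp2–sp3 coupling of an alkenyl triflate with a primary alkylzinc tolerates the ketone and the ester and should place the side chain on C5 with the double bond fixed at C5=C6.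

Step 12
Reactants: 17 keto ester
Product: 19 (1S,2R,4aR,8aR)-2,4a,8a-trimethyl-5-(4-methylpent-3-en-1-yl)-1,2,3,4,4a,7,8,8a-octahydronaphthalene-1-carboxylic acid, via hydrazone 18 (not isolated)
Conditions: N2H4·H2O, diethylene glycol, 130 °C; then KOH, 200 °C; aq. HCl work-up
Reagents that add atoms: potassium hydroxide ([K+].[OH-]; its oxygen ends in the carboxyl group)
Why: Wolff–Kishner reduction of the hindered C4 ketone with saponification of the methyl ester in the same operation; C1 can only equilibrate toward the required equatorial carboxyl (trans to the C2 methyl), and C4a has no hydrogen, so the C5=C6 alkene cannot move into conjugation.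

Step 13
Reactants: 19 acid; 20 [(4R)-2,2-dimethyl-1,3-dioxolan-4-yl]methanol ((R)-solketal)
Product: 21 [(4S)-2,2-dimethyl-1,3-dioxolan-4-yl]methyl (1S,2R,4aR,8aR)-2,4a,8a-trimethyl-5-(4-methylpent-3-en-1-yl)-1,2,3,4,4a,7,8,8a-octahydronaphthalene-1-carboxylate
Conditions: PPh3, DIAD, THF, 0 °C → rt
Reagents that add atoms: none
Why: Mitsunobu esterification activates the primary alcohol of 20, so the hindered carboxylate only has to act as nucleophile and the dioxolane stereocentre is not touched (its descriptor changes only through the priority rules).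

Step 14
Reactants: 21 acetonide ester
Product: 22 (2S)-2,3-dihydroxypropyl (1S,2R,4aR,8aR)-2,4a,8a-trimethyl-5-(4-methylpent-3-en-1-yl)-1,2,3,4,4a,7,8,8a-octahydronaphthalene-1-carboxylate
Conditions: AcOH/H2O 4:1, 40 °C
Reagents that add atoms: none
Why: Mild acid hydrolysis of the acetonide should spare the trisubstituted alkenes, and the hindered acyl group is expected to migrate only slowly.

Step 15
Reactants: 22 diol ester
Product: 23 (2S)-3-(acetyloxy)-2-hydroxypropyl (1S,2R,4aR,8aR)-2,4a,8a-trimethyl-5-(4-methylpent-3-en-1-yl)-1,2,3,4,4a,7,8,8a-octahydronaphthalene-1-carboxylate (target)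
Conditions: AcCl (1.05 equiv), 2,4,6-collidine, CH2Cl2, −78 °C
Reagents that add atoms: acetyl chloride (CC(=O)Cl)
Why: Low-temperature acylation with a hindered pyridine base should select the primary over the secondary hydroxyl and avoid acyl migration.

**Compound list**

1 | 4-hydroxybutan-2-one | CC(=O)CCO | starting material
2 | 2,2,6-trimethyl-4H-1,3-dioxin-4-one | CC1=CC(=O)OC(C)(C)O1 | starting material
3 | 3-oxobutyl 3-oxobutanoate | CC(=O)CC(=O)OCCC(C)=O | intermediate
4 | 3-acetyl-4-methyl-5,6-dihydro-2H-pyran-2-one | CC(=O)C1=C(C)CCOC1=O | intermediate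
5 | 3-[(1R)-1-hydroxyethyl]-4-methyl-5,6-dihydro-2H-pyran-2-one | C[C@@H](O)C1=C(C)CCOC1=O | intermediate
6 | 3-methylpentane-2,4-dione | CC(=O)C(C)C(C)=O | starting material
7 | 4-methyl-3-[(1S)-1-[(3-methyl-4-oxopent-2-en-2-yl)oxy]ethyl]-5,6-dihydro-2H-pyran-2-one | C[C@H](OC(C)=C(C)C(C)=O)C1=C(C)CCOC1=O | intermediate
8 | (3Z,4S)-3-ethylidene-4-methyl-4-(3-methyl-2,4-dioxopentan-3-yl)oxan-2-one | C/C=C1\C(=O)OCC[C@@]1(C)C(C)(C(C)=O)C(C)=O | intermediate
9 | (4aR,5S,8R,8aS)-5-acetyl-4a,5,8-trimethyl-3,4,4a,5,8,8a-hexahydro-1H-isochromene-1,6(7H)-dione | C[C@@H]1CC(=O)[C@](C)(C(C)=O)[C@]2(C)CCOC(=O)[C@@H]12 | intermediate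
10 | methyl (1S,2R,5S,6R)-5-acetyl-6-(2-bromoethyl)-2,5,6-trimethyl-4-oxocyclohexane-1-carboxylate | C[C@@H]1CC(=O)[C@](C)(C(C)=O)[C@](C)(CCBr)[C@H]1C(=O)OC | intermediate
11 | methyl (1S,2R,5S,6R)-5-acetyl-2,5,6-trimethyl-4-oxo-6-(2-oxoethyl)cyclohexane-1-carboxylate | C[C@@H]1CC(=O)[C@](C)(C(C)=O)[C@](C)(CC=O)[C@H]1C(=O)OC | intermediate
12 | methyl (1S,2R,4aR,8aR)-2,4a,8a-trimethyl-4,5-dioxo-1,2,3,4,4a,5,8,8a-octahydronaphthalene-1-carboxylate | C[C@@H]1CC(=O)[C@]2(C)C(=O)C=CC[C@]2(C)[C@H]1C(=O)OC | intermediate
13 | lithium C5 enolate of the 4,5-dioxo ester (C5–O–Li, C5=C6) | [Li+].C[C@@H]1CC(=O)[C@]2(C)C([O-])=CCC[C@]2(C)[C@H]1C(=O)OC | intermediate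
14 | methyl (1S,2R,4aS,8aR)-2,4a,8a-trimethyl-4-oxo-5-{[(trifluoromethyl)sulfonyl]oxy}-1,2,3,4,4a,7,8,8a-octahydronaphthalene-1-carboxylate | C[C@@H]1CC(=O)[C@]2(C)C(OS(=O)(=O)C(F)(F)F)=CCC[C@]2(C)[C@H]1C(=O)OC | intermediate
15 | 5-bromo-2-methylpent-2-ene | CC(C)=CCCBr | starting material
16 | bromo(4-methylpent-3-en-1-yl)zinc | CC(C)=CCC[Zn]Br | intermediate
17 | methyl (1S,2R,4aR,8aR)-2,4a,8a-trimethyl-5-(4-methylpent-3-en-1-yl)-4-oxo-1,2,3,4,4a,7,8,8a-octahydronaphthalene-1-carboxylate | C[C@@H]1CC(=O)[C@]2(C)C(CCC=C(C)C)=CCC[C@]2(C)[C@H]1C(=O)OC | intermediate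
18 | C4 hydrazone of 17 | C[C@@H]1CC(=NN)[C@]2(C)C(CCC=C(C)C)=CCC[C@]2(C)[C@H]1C(=O)OC | intermediate
19 | (1S,2R,4aR,8aR)-2,4a,8a-trimethyl-5-(4-methylpent-3-en-1-yl)-1,2,3,4,4a,7,8,8a-octahydronaphthalene-1-carboxylic acid | C[C@@H]1CC[C@]2(C)C(CCC=C(C)C)=CCC[C@]2(C)[C@H]1C(=O)O | intermediate
20 | [(4R)-2,2-dimethyl-1,3-dioxolan-4-yl]methanol | CC1(C)OC[C@@H](CO)O1 | starting material
21 | [(4S)-2,2-dimethyl-1,3-dioxolan-4-yl]methyl ester of 19 | CC1(C)OC[C@H](O1)COC(=O)[C@H]1[C@H](C)CC[C@]2(C)C(CCC=C(C)C)=CCC[C@]12C | intermediate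
22 | (2S)-2,3-dihydroxypropyl ester of 19 | OC[C@H](O)COC(=O)[C@H]1[C@H](C)CC[C@]2(C)C(CCC=C(C)C)=CCC[C@]12C | intermediate
23 | (2S)-3-(acetyloxy)-2-hydroxypropyl (1S,2R,4aR,8aR)-2,4a,8a-trimethyl-5-(4-methylpent-3-en-1-yl)-1,2,3,4,4a,7,8,8a-octahydronaphthalene-1-carboxylate | CC(=O)OC[C@H](O)COC(=O)[C@H]1[C@H](C)CC[C@]2(C)C(CCC=C(C)C)=CCC[C@]12C | target

**Step count**

Total steps: 15. Longest linear sequence: 14 (steps 1–9 and 11–15; step 10 is a one-step branch).

**Steps most likely to fail**

Step 5. The sigmatropic shift must join two fully substituted carbons and may be outrun by thermal fragmentation of the enol ether (loss of the diketone), and the ring closure may select poorly between the two acetyl groups. The fallback sets out from 4 (with 6) and comes back at 9. Conjugate addition of 6 to the doubly activated alkene of 4 (FeCl3·6H2O catalysis, or a cinchona-derived squaramide to set the quaternary centre) should give (4R)-3-acetyl-4-methyl-4-(3-methyl-2,4-dioxopentan-3-yl)oxan-2-one F1. Acid-catalysed aldol condensation (p-TsOH, PhMe, 80 °C) of one diketone acetyl group with the lactone-bound acetyl group should then give the enone lactone 5-acetyl-4a,5,8-trimethyl-3,4,4a,5-tetrahydro-1H-isochromene-1,6(8aH)-dione F2. Dissolving-metal reduction (Li, NH3, THF, −78 °C) should protonate C8 axially, leave its methyl equatorial and return 9. If the catalytic Michael step is not selective enough, the diastereomeric esters 21 would be separated after step 13.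

Step 4. The activated allylic alcohol may undergo C-alkylation of the diketone, allylic transposition or elimination instead of O-alkylation with clean inversion. The fallback sets out from 4 (with 6) and comes back at 7. Reduction of 4 with the (R)-CBS catalyst should give 3-[(1S)-1-hydroxyethyl]-4-methyl-5,6-dihydro-2H-pyran-2-one F3. Diketone 6 with HC(OMe)3 and catalytic p-TsOH in MeOH should give 4-methoxy-3-methylpent-3-en-2-one F4. Acid-catalysed vinylogous transesterification of F4 with F3 (PPTS, PhMe, 90 °C, methanol removed) forms the vinyl C–O bond with retention at the carbinol carbon and should return 7.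

Step 12. The hot basic medium may open ring A by retro-Michael cleavage before the hydrazone has formed, convert the ester into a hydrazide, or leave the hindered ketone unreduced. The fallback sets out from 17 and comes back at 19. NaBH4 (MeOH, 0 °C) should give the C4 alcohol, methyl 4-hydroxy-2,4a,8a-trimethyl-5-(4-methylpent-3-en-1-yl)-1,2,3,4,4a,7,8,8a-octahydronaphthalene-1-carboxylate F5 (either epimer). NaH, CS2 and MeI should give its S-methyl xanthate F6. Barton–McCombie deoxygenation (Bu3SnH, AIBN, PhMe, 110 °C) should give the methyl ester of 19, F7. LiSPr in HMPA at rt should cleave the ester by SN2 attack at the methyl group and return 19.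

Further compounds
F1 | step 5 | (4R)-3-acetyl-4-methyl-4-(3-methyl-2,4-dioxopentan-3-yl)oxan-2-one (C3 epimers) | CC(=O)C1C(=O)OCC[C@@]1(C)C(C)(C(C)=O)C(C)=O
F2 | step 5 | 5-acetyl-4a,5,8-trimethyl-3,4,4a,5-tetrahydro-1H-isochromene-1,6(8aH)-dione (ring fusion and C5 as in 9) | CC1=CC(=O)[C@](C)(C(C)=O)[C@]2(C)CCOC(=O)[C@@H]12
F3 | step 4 | 3-[(1S)-1-hydroxyethyl]-4-methyl-5,6-dihydro-2H-pyran-2-one | C[C@H](O)C1=C(C)CCOC1=O
F4 | step 4 | 4-methoxy-3-methylpent-3-en-2-one | COC(C)=C(C)C(C)=O
F5 | step 12 | methyl 4-hydroxy-2,4a,8a-trimethyl-5-(4-methylpent-3-en-1-yl)-1,2,3,4,4a,7,8,8a-octahydronaphthalene-1-carboxylate (C4 epimers) | C[C@@H]1CC(O)[C@]2(C)C(CCC=C(C)C)=CCC[C@]2(C)[C@H]1C(=O)OC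
F6 | step 12 | S-methyl xanthate of F5 | C[C@@H]1CC(OC(=S)SC)[C@]2(C)C(CCC=C(C)C)=CCC[C@]2(C)[C@H]1C(=O)OC
F7 | step 12 | methyl (1S,2R,4aR,8aR)-2,4a,8a-trimethyl-5-(4-methylpent-3-en-1-yl)-1,2,3,4,4a,7,8,8a-octahydronaphthalene-1-carboxylate | C[C@@H]1CC[C@]2(C)C(CCC=C(C)C)=CCC[C@]2(C)[C@H]1C(=O)OC
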